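**Retrosynthetic overview**

- The route rests on the left-hand trans-fused oxepane–cyclohexane (ether O, C19 = OCMe2, C20 = CHOH, C14 = quaternary C–CH3, C15 = O–CH at the ring fusion, C13 = CH bearing the bridge, C18 = C(CH3)OH). Its O–C19 and C13–C14 bonds are made together from an acyclic 1,5-bis-epoxide whose carbon terminator is the enol silane of a β-keto ester.
- Last disconnections: C18–CH3 (organocerium, equatorial attack), the C7' carbinol (CBS reduction), and the C13–CH2–CH2–C5' bridge (vinylogous Mukaiyama–Michael addition of a hydroazulenone dienol silane to the C13 methylene ketone).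
- Left half: both rings close in one cascade; the acyclic precursor comes from geranyl bromide and ethyl acetoacetate, and Shi epoxidation sets C15 and C20.
- Right half: cyclopentane first (metathesis of linalool), then a second five-membered ring (Ireland–Claisen, diazoketone cyclopropanation, homoconjugate hydration), then two-carbon expansion to the seven-membered ring and Stork–Danheiser transposition.

Key step: step 4

Remark 1: left-half atoms carry the labels C13–C20 given above; right-half atoms carry primed azulene locants (C1' = C(CH3)OH, C3a'/C8a' = ring fusion, C4' = CMe2, C5'=C6' = alkene, C7' = CHOH, C8' = CH2).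
Remark 2: (S)-(+)-linalool of high enantiomeric purity is assumed to be purchasable; it is the source of the right-half configuration.

**Left half**

Step 1
Reactants: 1 geranyl bromide; 2 ethyl acetoacetate
Product: 3 ethyl (6E)-7,11-dimethyl-3-oxododeca-6,10-dienoate
Conditions: NaH, THF, 0 °C; n-BuLi, 0 °C; then 1, 0 °C → rt; aq. NH4Cl
Reagents that add atoms: none
Why: Alkylation of the acetoacetate dianion: the terminal (γ) carbanion is the more nucleophilic site and displaces the allylic bromide by SN2 without moving the E double bond.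

Step 2
Reactants: 3 ethyl (6E)-7,11-dimethyl-3-oxododeca-6,10-dienoate
Product: 4 ethyl (2Z,6E)-3-(tert-butyldimethylsilyloxy)-7,11-dimethyldodeca-2,6,10-trienoate
Conditions: t-BuMe2SiOTf, Et3N, CH2Cl2, 0 °C; aq. NaHCO3
Reagents that add atoms: tert-butyldimethylsilyl triflate, CC(C)(C)[Si](C)(C)OS(=O)(=O)C(F)(F)F
Why: Soft enolization of the β-keto ester and O-silylation by the silyl triflate give the conjugated Z enol silane, whose acrylate-type double bond is electron-poor enough to escape the dioxirane of the next step.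

Step 3
Reactants: 4 ethyl (2Z,6E)-3-(tert-butyldimethylsilyloxy)-7,11-dimethyldodeca-2,6,10-trienoate
Product: 5 ethyl (2Z,6R,7R,10R)-3-(tert-butyldimethylsilyloxy)-6,7:10,11-diepoxy-7,11-dimethyldodec-2-enoate
Conditions: D-fructose-derived Shi ketone (0.6 equiv), KHSO5, K2CO3, Bu4NHSO4, borate buffer, MeCN/CH2(OMe)2/H2O, 0 °C
Reagents that add atoms: potassium peroxymonosulfate, [K+].[O-]S(=O)(=O)OO
Why: Shi asymmetric epoxidation: the dioxirane of the D-fructose-derived ketone oxidizes the two electron-rich trisubstituted alkenes through a spiro transition state under reagent control (6R,7R and 10R), while the ester-conjugated enol ether is left alone.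

Step 4
Reactants: 5 ethyl (2Z,6R,7R,10R)-3-(tert-butyldimethylsilyloxy)-6,7:10,11-diepoxy-7,11-dimethyldodec-2-enoate
Product: 7 ethyl (3R,5aR,6R,9aR)-3-hydroxy-2,2,5a-trimethyl-7-oxodecahydro-1-benzoxepine-6-carboxylate (trans-fused; C20 = C3, C14 = C5a, C13 = C6, C15 = C9a), via trimethylsilyl ether 6 (not isolated)
Conditions: Me3SiOTf (1.3 equiv), 2,6-di-tert-butyl-4-methylpyridine, CH2Cl2, −78 °C; aq. NaHCO3; then 1 M HCl, THF, 0 °C
Reagents that add atoms: none
Why: Silylation of the terminal epoxide lets the oxygen of the internal epoxide attack the tertiary carbon C19 to give a bicyclic epoxonium ion, which the enol silane carbon C13 opens at the tertiary carbon C14 with inversion; the silyl group then leaves the oxocarbenium ion as t-BuMe2SiOTf. The closest known reaction type is the Lewis-acid tandem oxa-/carbacyclization of 1,5-bis-epoxides terminated by an enol silane. The oxepane closes in the 7-endo mode (O onto C19) and the cyclohexanone in the 6-endo mode through a chair. C14 is set by anti opening of the (6R,7R) E-epoxide (trans ring fusion, axial methyl), C15 and C20 are carried over unchanged from the Shi epoxides, and C13 settles by enolization as the equatorial ester. The step needs endo opening at both tertiary epoxide carbons and capture of the epoxonium ion by carbon and not by triflate or proton loss; the trisubstituted epoxides, the low temperature with a hindered pyridine base, and the π-nucleophile tethered for a six-membered chair should secure this.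

Step 5
Reactants: 7 ethyl (3R,5aR,6R,9aR)-3-hydroxy-2,2,5a-trimethyl-7-oxodecahydro-1-benzoxepine-6-carboxylate
Product: 8 ethyl (3R,5aR,9aR)-3,7-bis(tert-butyldimethylsilyloxy)-2,2,5a-trimethyl-2,3,4,5,5a,8,9,9a-octahydro-1-benzoxepine-6-carboxylate (C20 silyl ether, C13=C18 enol silane)
Conditions: t-BuMe2SiOTf (2.6 equiv), Et3N, CH2Cl2, 0 °C → rt; aq. NaHCO3
Reagents that add atoms: tert-butyldimethylsilyl triflate, CC(C)(C)[Si](C)(C)OS(=O)(=O)C(F)(F)F
Why: The silyl triflate with amine base silylates the hindered C20 hydroxyl and the enol of the β-keto ester in one operation (silyl ether and enol silane formation), so that the ester can be reduced without touching C18; any C20 tert-butyldimethylsilyl ether already formed in step 4 converges here.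

Step 6
Reactants: 8 ethyl (3R,5aR,9aR)-3,7-bis(tert-butyldimethylsilyloxy)-2,2,5a-trimethyl-2,3,4,5,5a,8,9,9a-octahydro-1-benzoxepine-6-carboxylate
Product: 10 (3R,5aR,9aR)-3-(tert-butyldimethylsilyloxy)-2,2,5a-trimethyl-6-methylideneoctahydro-1-benzoxepin-7(2H)-one, via allylic alcohol 9 (not isolated)
Conditions: i-Bu2AlH (3 equiv), CH2Cl2, −78 °C; then 1 M HCl, THF, 0 °C
Reagents that add atoms: none
Why: Hydride reduction of the vinylogous carbonate gives the allylic alcohol, and acid then ionizes it with the help of the enol silane oxygen and removes the silyl group (the classical β-keto ester to α-methylene ketone sequence), which fixes the exocyclic methylene on C13 and not on C17.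

**Right half**

Step 7
Reactants: 11 (S)-(+)-linalool
Product: 12 (S)-1-methylcyclopent-2-en-1-ol
Conditions: second-generation Grubbs catalyst (1 mol %), CH2Cl2, 40 °C
Reagents that add atoms: none
Why: Ring-closing metathesis of the vinyl and prenyl termini extrudes isobutene and forms the cyclopentene without touching the tertiary carbinol stereocentre.

Step 8
Reactants: 12 (S)-1-methylcyclopent-2-en-1-ol
Product: 13 (S)-1-methylcyclopent-2-en-1-yl 2-methylpropanoate
Conditions: n-BuLi, THF, −78 °C; i-PrCOCl, −78 → 0 °C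
Reagents that add atoms: isobutyryl chloride, CC(C)C(Cl)=O
Why: Acylation of the lithium alkoxide avoids the acid-promoted ionization to which the tertiary allylic alcohol is prone.

Step 9
Reactants: 13 (S)-1-methylcyclopent-2-en-1-yl 2-methylpropanoate
Product: 16 (R)-2-methyl-2-(3-methylcyclopent-2-en-1-yl)propanoic acid, via silyl ketene acetal 14 (not isolated), via trimethylsilyl ester 15 (not isolated)
Conditions: LiN(i-Pr)2, Me3SiCl, THF, −78 → 60 °C; then 1 M HCl
Reagents that add atoms: none
Why: Ireland–Claisen rearrangement: the silyl ketene acetal undergoes a suprafacial [3,3] shift, so the new C3a'–C4' bond (quaternary C4') forms on the ring face that carried the oxygen and the carbinol chirality is transferred to C3a'.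

Step 10
Reactants: 16 (R)-2-methyl-2-(3-methylcyclopent-2-en-1-yl)propanoic acid
Product: 18 1-diazo-3-methyl-3-[(1R)-3-methylcyclopent-2-en-1-yl]butan-2-one, via acid chloride 17 (not isolated)
Conditions: (COCl)2, DMF (cat.), CH2Cl2, 0 °C → rt; then CH2N2 (3 equiv), Et2O, 0 °C
Reagents that add atoms: diazomethane, C=[N+]=[N-]
Why: Acylation of diazomethane by the acid chloride (first stage of an Arndt–Eistert sequence) gives the diazoketone, and excess diazomethane takes up the hydrogen chloride.

Step 11
Reactants: 18 1-diazo-3-methyl-3-[(1R)-3-methylcyclopent-2-en-1-yl]butan-2-one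
Product: 19 (1S,2R,5R,8S)-4,4,8-trimethyltricyclo[3.3.0.0^2,8]octan-3-one
Conditions: Rh2(OAc)4 (1 mol %), CH2Cl2, rt, slow addition
Reagents that add atoms: none
Why: Rhodium-carbenoid intramolecular cyclopropanation of the trisubstituted ring alkene: the three-atom tether can only reach the face on which the side chain sits, which sets C8a' cis to C3a'.

Step 12
Reactants: 19 (1S,2R,5R,8S)-4,4,8-trimethyltricyclo[3.3.0.0^2,8]octan-3-one
Product: 20 (3aR,6R,6aR)-6-hydroxy-3,3,6-trimethylhexahydropentalen-2(1H)-one (cis-fused; hydroxyl cis to the ring-fusion hydrogens)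
Conditions: 1 M HClO4 (aq.), THF, 0 °C → rt
Reagents that add atoms: water, O
Why: Acid-catalysed homoconjugate addition of water to the cyclopropyl ketone cleaves the external cyclopropane bond to the methyl-bearing tertiary carbon with inversion (attack on the convex face), placing the hydroxyl on the side of the ring-fusion hydrogens.

Step 13
Reactants: 20 (3aR,6R,6aR)-6-hydroxy-3,3,6-trimethylhexahydropentalen-2(1H)-one
Product: 21 bis(trimethylsilyl) derivative of 20 (tertiary silyl ether; enol silane C5'=C8')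
Conditions: Me3SiOTf (2.5 equiv), Et3N, CH2Cl2, 0 °C; aq. NaHCO3
Reagents that add atoms: trimethylsilyl triflate, C[Si](C)(C)OS(=O)(=O)C(F)(F)F
Why: Silyl triflate and amine silylate the tertiary alcohol and convert the ketone into its only possible enol silane, since C4' is quaternary.

Step 14
Reactants: 21 bis(trimethylsilyl) derivative of 20
Product: 22 dichlorocyclobutanone adduct (cyclobutanone fused at C5'–C8'; CCl2 on C5', C=O on C8'; ketene added on the convex face)
Conditions: Cl2CHCOCl, Et3N, hexane, rt
Reagents that add atoms: dichloroacetyl chloride, ClC(Cl)C(Cl)=O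
Why: [2+2] cycloaddition of dichloroketene, generated in the flask, with the enol silane: the ketene carbonyl carbon bonds to the nucleophilic C8' and the dichloromethylene carbon to C5'.

Step 15
Reactants: 22 dichlorocyclobutanone adduct
Product: 24 (1R,3aR,8aR)-1-hydroxy-1,4,4-trimethyloctahydroazulene-5,7-dione, via dechlorinated cyclobutanone 23 (not isolated)
Conditions: Zn, AcOH, rt; then H2O, i-PrOH, 80 °C
Reagents that add atoms: none
Why: Zinc removes both chlorines, and desilylation in hot aqueous acid triggers retro-aldol opening of the ring-fusion bond of the β-oxy cyclobutanone, a two-carbon ring expansion to the cycloheptane-1,3-dione.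

Step 16
Reactants: 24 (1R,3aR,8aR)-1-hydroxy-1,4,4-trimethyloctahydroazulene-5,7-dione
Product: 25 (1R,3aR,8aR)-1-hydroxy-1,4,4,6-tetramethyloctahydroazulene-5,7-dione (C6' epimers)
Conditions: MeI, K2CO3, acetone, reflux
Reagents that add atoms: iodomethane, CI
Why: C-Alkylation of the 1,3-diketone at the doubly activated C6'.

Step 17
Reactants: 25 (1R,3aR,8aR)-1-hydroxy-1,4,4,6-tetramethyloctahydroazulene-5,7-dione
Product: 26 (1R,3aR,8aR)-1-hydroxy-7-methoxy-1,4,4,6-tetramethyl-2,3,3a,4,8,8a-hexahydroazulen-5(1H)-one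
Conditions: MeOH, HC(OMe)3, TsOH·H2O (cat.), rt
Reagents that add atoms: methanol, CO
Why: Acid-catalysed enol ether formation is directed to the less hindered C7' carbonyl, because an alkoxy-bearing sp2 carbon next to the quaternary C4' is disfavoured, as in the known behaviour of 4,4-dimethylcyclohexane-1,3-dione.

Step 18
Reactants: 26 (1R,3aR,8aR)-1-hydroxy-7-methoxy-1,4,4,6-tetramethyl-2,3,3a,4,8,8a-hexahydroazulen-5(1H)-one
Product: 28 (1R,3aR,8aR)-1-hydroxy-1,4,4,5,6-pentamethyl-2,3,3a,4,8,8a-hexahydroazulen-7(1H)-one, via tertiary carbinol 27 (not isolated)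
Conditions: MeLi (3 equiv), CeCl3, THF, −78 → 0 °C; then 1 M HCl, THF, rt
Reagents that add atoms: methyllithium, [Li]C
Why: Stork–Danheiser sequence: 1,2-addition of the organocerium reagent to the vinylogous ester carbonyl and acid hydrolysis of the resulting carbinol transpose the enone and install the C5' methyl.

Step 19
Reactants: 28 (1R,3aR,8aR)-1-hydroxy-1,4,4,5,6-pentamethyl-2,3,3a,4,8,8a-hexahydroazulen-7(1H)-one
Product: 29 extended dienol silane of 28 (C7'–OSiEt3, C6'=C7', exocyclic C5'=CH2; C1'–OSiEt3)
Conditions: KN(SiMe3)2 (2.2 equiv), THF, −78 → 0 °C; Et3SiCl, −78 °C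
Reagents that add atoms: chlorotriethylsilane, CC[Si](Cl)(CC)CC
Why: Under equilibrating conditions the linearly conjugated dienolate is the thermodynamic anion, and because C4' is quaternary only the C5' methyl can supply the γ-hydrogen; the silyl chloride traps it on oxygen and also silylates the tertiary alkoxide.

**Union and completion**

Step 20
Reactants: 10 (3R,5aR,9aR)-3-(tert-butyldimethylsilyloxy)-2,2,5a-trimethyl-6-methylideneoctahydro-1-benzoxepin-7(2H)-one; 29 extended dienol silane of 28
Product: 30 coupled enone (C13=C18–OSiEt3 enol silane of the left bicycle joined through CH2CH2 to C5' of the 1'-triethylsilyloxy hydroazulen-7'-one; C20–OSi-t-BuMe2)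
Conditions: Tf2NH (5 mol %), CH2Cl2, −78 °C; Et3N quench
Reagents that add atoms: none
Why: Vinylogous Mukaiyama–Michael addition catalysed by the silyl triflimide formed in the flask: the unhindered exocyclic γ-carbon of the dienol silane (C6' is fully substituted) adds to the silyl-activated methylene ketone, and silyl transfer leaves C18 masked as its enol silane while the enone is regenerated.

Step 21
Reactants: 30 coupled enone
Product: 31 (7'S)-allylic alcohol of 30
Conditions: (R)-2-methyl-CBS-oxazaborolidine (0.5 equiv), catecholborane, toluene, −78 °C; aq. NaOH wash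
Reagents that add atoms: none
Why: Corey–Bakshi–Shibata reduction: the oxazaborolidine differentiates the alkenyl and methylene flanks of the only free carbonyl and should give the 7'S alcohol, reinforced by hydride attack on the convex face of the cis-fused bicycle; catecholborane at low temperature leaves the enol silane alone.

Step 22
Reactants: 31 (7'S)-allylic alcohol of 30
Product: 32 keto triol (C18 ketone, C13–H with equatorial side chain; free hydroxyls at C20, C1' and C7')
Conditions: Bu4NF (6 equiv), THF, 0 → 40 °C; aq. NH4Cl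
Reagents that add atoms: none
Why: Fluoride removes the three silyl groups, and the enolate set free at C13 is protonated from the face opposite the axial C14 methyl, which is also the thermodynamic outcome (equatorial side chain).

Step 23
Reactants: 32 keto triol
Product: 33 CNP0276044.1 (target)
Conditions: MeLi, CeCl3 (8 equiv each), THF, −78 → −40 °C; aq. NH4Cl
Reagents that add atoms: methyllithium, [Li]C
Why: Organocerium addition to the hindered enolizable ketone: the axial C14 methyl blocks the axial trajectory, so methyl enters equatorially and the C18 hydroxyl becomes axial, as in the target.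

**Compound list**

1 | geranyl bromide | CC(C)=CCC/C(C)=C/CBr | starting material
2 | ethyl acetoacetate | CCOC(=O)CC(C)=O | starting material
3 | ethyl (6E)-7,11-dimethyl-3-oxododeca-6,10-dienoate | CCOC(=O)CC(=O)CC/C=C(\C)CCC=C(C)C | intermediate
4 | ethyl (2Z,6E)-3-(tert-butyldimethylsilyloxy)-7,11-dimethyldodeca-2,6,10-trienoate | CC(C)=CCC/C(C)=C/CC/C(O[Si](C)(C)C(C)(C)C)=C/C(=O)OCC | intermediate
5 | ethyl (2Z,6R,7R,10R)-3-(tert-butyldimethylsilyloxy)-6,7:10,11-diepoxy-7,11-dimethyldodec-2-enoate | CC1(C)O[C@@H]1CC[C@@]1(C)O[C@@H]1CC/C(O[Si](C)(C)C(C)(C)C)=C/C(=O)OCC | intermediate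
6 | C20 trimethylsilyl ether of 7 | CCOC(=O)[C@@H]1[C@@]2(C)CC[C@@H](O[Si](C)(C)C)C(C)(C)O[C@@H]2CCC1=O | intermediate
7 | ethyl (3R,5aR,6R,9aR)-3-hydroxy-2,2,5a-trimethyl-7-oxodecahydro-1-benzoxepine-6-carboxylate | CCOC(=O)[C@@H]1[C@@]2(C)CC[C@@H](O)C(C)(C)O[C@@H]2CCC1=O | intermediate
8 | ethyl (3R,5aR,9aR)-3,7-bis(tert-butyldimethylsilyloxy)-2,2,5a-trimethyl-2,3,4,5,5a,8,9,9a-octahydro-1-benzoxepine-6-carboxylate | CCOC(=O)C=1[C@@]2(C)CC[C@@H](O[Si](C)(C)C(C)(C)C)C(C)(C)O[C@@H]2CCC=1O[Si](C)(C)C(C)(C)C | intermediate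
9 | allylic alcohol from 8 (CH2OH on C13, C13=C18 enol silane) | OCC=1[C@@]2(C)CC[C@@H](O[Si](C)(C)C(C)(C)C)C(C)(C)O[C@@H]2CCC=1O[Si](C)(C)C(C)(C)C | intermediate
10 | (3R,5aR,9aR)-3-(tert-butyldimethylsilyloxy)-2,2,5a-trimethyl-6-methylideneoctahydro-1-benzoxepin-7(2H)-one | C=C1[C@@]2(C)CC[C@@H](O[Si](C)(C)C(C)(C)C)C(C)(C)O[C@@H]2CCC1=O | intermediate
11 | (S)-(+)-linalool | C=C[C@@](C)(O)CCC=C(C)C | starting material
12 | (S)-1-methylcyclopent-2-en-1-ol | O[C@]1(C)C=CCC1 | intermediate
13 | (S)-1-methylcyclopent-2-en-1-yl 2-methylpropanoate | CC(C)C(=O)O[C@]1(C)C=CCC1 | intermediate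
14 | trimethylsilyl ketene acetal of 13 | CC(C)=C(O[Si](C)(C)C)O[C@]1(C)C=CCC1 | intermediate
15 | trimethylsilyl ester of 16 | C[Si](C)(C)OC(=O)C(C)(C)[C@@H]1CCC(C)=C1 | intermediate
16 | (R)-2-methyl-2-(3-methylcyclopent-2-en-1-yl)propanoic acid | OC(=O)C(C)(C)[C@@H]1CCC(C)=C1 | intermediate
17 | acid chloride of 16 | ClC(=O)C(C)(C)[C@@H]1CCC(C)=C1 | intermediate
18 | 1-diazo-3-methyl-3-[(1R)-3-methylcyclopent-2-en-1-yl]butan-2-one | [N-]=[N+]=CC(=O)C(C)(C)[C@@H]1CCC(C)=C1 | intermediate
19 | (1S,2R,5R,8S)-4,4,8-trimethyltricyclo[3.3.0.0^2,8]octan-3-one | O=C1C(C)(C)[C@@H]2CC[C@@]3(C)[C@@H]2[C@@H]13 | intermediate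
20 | (3aR,6R,6aR)-6-hydroxy-3,3,6-trimethylhexahydropentalen-2(1H)-one | O=C1C(C)(C)[C@@H]2CC[C@@](C)(O)[C@@H]2C1 | intermediate
21 | bis(trimethylsilyl) derivative of 20 (silyl ether and enol silane) | CC1(C)[C@@H]2CC[C@@](C)(O[Si](C)(C)C)[C@@H]2C=C1O[Si](C)(C)C | intermediate
22 | dichlorocyclobutanone adduct of 21 | CC1(C)[C@@H]2CC[C@@](C)(O[Si](C)(C)C)[C@@H]2[C@H]3C(=O)C(Cl)(Cl)[C@@]13O[Si](C)(C)C | intermediate
23 | dechlorinated cyclobutanone | CC1(C)[C@@H]2CC[C@@](C)(O[Si](C)(C)C)[C@@H]2[C@H]3C(=O)C[C@@]13O[Si](C)(C)C | intermediate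
24 | (1R,3aR,8aR)-1-hydroxy-1,4,4-trimethyloctahydroazulene-5,7-dione | O=C1CC(=O)C(C)(C)[C@@H]2CC[C@@](C)(O)[C@@H]2C1 | intermediate
25 | (1R,3aR,8aR)-1-hydroxy-1,4,4,6-tetramethyloctahydroazulene-5,7-dione (C6' epimers) | O=C1C(C)C(=O)C(C)(C)[C@@H]2CC[C@@](C)(O)[C@@H]2C1 | intermediate
26 | (1R,3aR,8aR)-1-hydroxy-7-methoxy-1,4,4,6-tetramethyl-2,3,3a,4,8,8a-hexahydroazulen-5(1H)-one | COC1=C(C)C(=O)C(C)(C)[C@@H]2CC[C@@](C)(O)[C@@H]2C1 | intermediate
27 | tertiary carbinol from methyl addition to 26 (C5' epimers) | COC1=C(C)C(C)(O)C(C)(C)[C@@H]2CC[C@@](C)(O)[C@@H]2C1 | intermediate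
28 | (1R,3aR,8aR)-1-hydroxy-1,4,4,5,6-pentamethyl-2,3,3a,4,8,8a-hexahydroazulen-7(1H)-one | CC1=C(C)C(C)(C)[C@@H]2CC[C@@](C)(O)[C@@H]2CC1=O | intermediate
29 | extended bis(triethylsilyl) dienol silane of 28 | CC=1C(=C)C(C)(C)[C@@H]2CC[C@@](C)(O[Si](CC)(CC)CC)[C@@H]2CC=1O[Si](CC)(CC)CC | intermediate
30 | coupled enone with C18 triethylsilyl enol ether | CC1=C(CCC=3[C@@]4(C)CC[C@@H](O[Si](C)(C)C(C)(C)C)C(C)(C)O[C@@H]4CCC=3O[Si](CC)(CC)CC)C(C)(C)[C@@H]2CC[C@@](C)(O[Si](CC)(CC)CC)[C@@H]2CC1=O | intermediate
31 | (7'S)-allylic alcohol of 30 | CC1=C(CCC=3[C@@]4(C)CC[C@@H](O[Si](C)(C)C(C)(C)C)C(C)(C)O[C@@H]4CCC=3O[Si](CC)(CC)CC)C(C)(C)[C@@H]2CC[C@@](C)(O[Si](CC)(CC)CC)[C@@H]2C[C@@H]1O | intermediate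
32 | keto triol (C18 ketone, 13R side chain equatorial) | CC1=C(CC[C@@H]3[C@@]4(C)CC[C@@H](O)C(C)(C)O[C@@H]4CCC3=O)C(C)(C)[C@@H]2CC[C@@](C)(O)[C@@H]2C[C@@H]1O | intermediate
33 | CNP0276044.1 | CC1=C(CC[C@@H]2[C@@]3(C)CC[C@@H](O)C(C)(C)O[C@@H]3CC[C@]2(C)O)C(C)(C)[C@@H]2CC[C@@](C)(O)[C@@H]2C[C@@H]1O | target

**Step count and risks**

Total step count: 23. Longest linear sequence: 17 steps (steps 7–19, then 20–23, from (S)-linalool); the left branch needs 6 steps before the union.

Steps most likely to fail:

1. Step 4. The ester-conjugated enol silane may react too slowly, so that the epoxonium ion is lost to proton elimination or triflate capture, or the first closure may run 6-exo. The fallback sets out from 5 and gives the terminator the character of a simple ketone enol silane. Reduction of the ester with i-Bu2AlH should give the allylic alcohol F1, and silylation (t-BuMe2SiCl, imidazole) its primary silyl ether F2. The same cascade, promoted by t-BuMe2SiOTf so that O20 keeps the silyl group, should give the 13-(silyloxymethyl) ketone F3. β-Elimination of silanol with DBU then comes back to the route at 10.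

2. Step 20. The dienol silane may be consumed by protodesilylation, or the methylene ketone may oligomerize before the γ-carbon adds. The fallback reverses the polarity and sets out from 26 and 7. CH2=CHMgBr with CeCl3 adds to 26 to give the vinyl carbinol F4, which acid converts into the 5'-vinyl dienone F5. Keto ester 7 adds 1,6 to F5 (Cs2CO3, MeCN) to give the quaternary keto ester adduct F6. CBS reduction of its enone (the carbonyl next to the quaternary C13 should stay inert) gives the allylic alcohol F7. Krapcho dealkoxycarbonylation (LiCl, wet DMSO, 140 °C) comes back to the route at 32. This path also bypasses step 19.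

3. Step 19. Kinetic deprotonation at C8' would give the cross-conjugated dienol silane and the wrong nucleophilic carbon. The fallback makes the diene regiospecifically and sets out from 26. Silylation (Et3SiOTf, 2,6-lutidine) gives the triethylsilyl ether F8, and MeLi with CeCl3 gives the carbinol F9. Dehydration with MsCl and Et3N, in which only the new methyl can lose a proton, gives the 7'-methoxy-5'-methylidene diene F10. F10 adds through its exocyclic carbon to 10 activated by one equivalent of Et3SiOTf; bicarbonate quench hydrolyses the methyl oxocarbenium ion, and the route is rejoined at 30.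

**Further compounds**

F1 | step 4 | (2Z,6R,7R,10R)-3-(tert-butyldimethylsilyloxy)-6,7:10,11-diepoxy-7,11-dimethyldodec-2-en-1-ol | CC1(C)O[C@@H]1CC[C@@]1(C)O[C@@H]1CC/C(O[Si](C)(C)C(C)(C)C)=C/CO
F2 | step 4 | primary tert-butyldimethylsilyl ether of F1 | CC1(C)O[C@@H]1CC[C@@]1(C)O[C@@H]1CC/C(O[Si](C)(C)C(C)(C)C)=C/CO[Si](C)(C)C(C)(C)C
F3 | step 4 | 13-(silyloxymethyl) ketone with C20 silyl ether (C13 epimers) | CC(C)(C)[Si](C)(C)OCC1[C@@]2(C)CC[C@@H](O[Si](C)(C)C(C)(C)C)C(C)(C)O[C@@H]2CCC1=O
F4 | step 20 | vinyl carbinol from 26 (C5' epimers) | COC1=C(C)C(O)(C=C)C(C)(C)[C@@H]2CC[C@@](C)(O)[C@@H]2C1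
F5 | step 20 | (1R,3aR,8aR)-5-ethenyl-1-hydroxy-1,4,4,6-tetramethyl-2,3,3a,4,8,8a-hexahydroazulen-7(1H)-one | CC1=C(C=C)C(C)(C)[C@@H]2CC[C@@](C)(O)[C@@H]2CC1=O
F6 | step 20 | 1,6-adduct of 7 and F5 (quaternary C13 bearing CO2Et, configuration at C13 not fixed) | CC1=C(CCC3(C(=O)OCC)[C@@]4(C)CC[C@@H](O)C(C)(C)O[C@@H]4CCC3=O)C(C)(C)[C@@H]2CC[C@@](C)(O)[C@@H]2CC1=O
F7 | step 20 | (7'S)-allylic alcohol of F6 | CC1=C(CCC3(C(=O)OCC)[C@@]4(C)CC[C@@H](O)C(C)(C)O[C@@H]4CCC3=O)C(C)(C)[C@@H]2CC[C@@](C)(O)[C@@H]2C[C@@H]1O
F8 | step 19 | triethylsilyl ether of 26 | COC1=C(C)C(=O)C(C)(C)[C@@H]2CC[C@@](C)(O[Si](CC)(CC)CC)[C@@H]2C1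
F9 | step 19 | tertiary carbinol from methyl addition to F8 (C5' epimers) | COC1=C(C)C(C)(O)C(C)(C)[C@@H]2CC[C@@](C)(O[Si](CC)(CC)CC)[C@@H]2C1
F10 | step 19 | 7'-methoxy-5'-methylidene diene | COC1=C(C)C(=C)C(C)(C)[C@@H]2CC[C@@](C)(O[Si](CC)(CC)CC)[C@@H]2C1
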